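**Plan**

1. Cuts: the exocyclic C=CH2 (back to a ketone); the bond from that carbon to the linker CH2 (ring-B aldehyde plus ring-A methylene Grignard reagent); in ring B the bonds C1'–C2' and C5'=C6' (to 3-[(4-methoxybenzyl)oxy]propanal and methyl vinyl ketone).
2. Enabling feature: ring B (bromohydrin cyclohexane; C1' = methine bearing the linker, C4' = C(OH)CH3, C5' = CHBr) has C4' para to C1' and bromine next to C4'. This is the pattern of a 4-substituted cyclohex-2-enone with C4' as carbonyl carbon and C5'=C6' as the alkene.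
3. Forward order: ring B is closed by Michael–aldol annulation and taken to the bromohydrin aldehyde; ring A (the epoxide-bearing ring) comes from (S)-carvone; the fragments are joined by Grignard addition, then epoxide, ketone and methylene follow. A 4-methoxybenzyl ether is chosen because its alkoxide is a poor leaving group in the annulation and it can later be removed beside a silyl ether.
4. Ring-B stereochemistry: the amine catalyst sets C1'; the position of the enone alkene decides which α-carbon is brominated; axial bromination and methyl addition anti to C–Br relay C1' to C5' and C4'.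
5. Remark on the chemistry: kinetic bromination is expected to enter trans to the C1' substituent, so C1' is built opposite to the target ((S)-enone from the (R)-catalyst) and is inverted by equilibration at the ketone stage (step 17).
6. Ring-A stereochemistry: C5 of carvone is kept, the C6 side chain enters trans to isopropenyl, and a hydroxyl-directed epoxidation places the epoxide cis to that side chain.

Key step: step 3

**Route**

Step 1
Reactants: 1 propane-1,3-diol
Product: 2 3-[(4-methoxybenzyl)oxy]propan-1-ol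
Conditions: NaH (1 equiv), THF, 0 °C; 4-methoxybenzyl chloride, Bu4NI (cat.), rt; diol in excess
Reagents that add atoms: 4-methoxybenzyl chloride, COc1ccc(CCl)cc1
Why: Williamson etherification of the mono-alkoxide of a symmetrical diol used in excess should give mainly the mono-ether, and no stereocentre is formed.

Step 2
Reactants: 2 3-[(4-methoxybenzyl)oxy]propan-1-ol
Product: 3 3-[(4-methoxybenzyl)oxy]propanal
Conditions: TEMPO (cat.), PhI(OAc)2, CH2Cl2, rt
Reagents that add atoms: none
Why: TEMPO-catalysed alcohol oxidation stops at the aldehyde under non-basic conditions, which spares this β-alkoxy aldehyde from elimination.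

Step 3
Reactants: 3 3-[(4-methoxybenzyl)oxy]propanal; 4 methyl vinyl ketone
Product: 6 (S)-4-{[(4-methoxybenzyl)oxy]methyl}cyclohex-2-en-1-one, via keto aldehyde 5 (not isolated)
Conditions: (R)-2-[methoxy(diphenyl)methyl]pyrrolidine (5 mol%), ethyl 3,4-dihydroxybenzoate (20 mol%), neat, 4 °C; then LiOH (cat.), iPrOH, rt
Reagents that add atoms: none
Why: The catalyst condenses with 3 to an E-enamine whose face on the side of the methoxydiphenylmethyl group is shielded, so the α-carbon (future C1') adds to the β-carbon of 4 from the open face and hydrolysis releases the catalyst and keto aldehyde 5 (bond C1'–C2'). LiOH then forms the methyl-ketone enolate, which attacks the aldehyde in a 6-(enolendo)-exo-trig aldol closure, and loss of water gives the enone (bond C5'=C6'), so ring B arises in one operation. The closest known reaction type is the prolinol-ether-catalysed Michael addition of aldehydes to methyl vinyl ketone followed by aldol condensation to 4-substituted cyclohex-2-enones (a Robinson-type annulation). The only new stereocentre, C1', is controlled by the catalyst: the (R)-catalyst should give (R)-5 and hence (S)-6, the enantiomer needed because C1' is inverted later. The step needs enantiofacial selectivity and survival of both the stereocentre and the β-ether oxygen; both threats pass through the enolate or enamine at C1' and are held back by the acid co-catalyst, the low temperature, the fast intramolecular aldol and the poor leaving-group ability of a benzyl-type alkoxide. Regioselectivity of the aldol is secured because only the methyl-ketone enolate can reach the aldehyde through a six-membered ring and dehydrate into conjugation.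

Step 4
Reactants: 6 (S)-4-{[(4-methoxybenzyl)oxy]methyl}cyclohex-2-en-1-one
Product: 7 triethyl{[(4S)-4-{[(4-methoxybenzyl)oxy]methyl}cyclohex-1-en-1-yl]oxy}silane
Conditions: Et3SiH, RhCl(PPh3)3 (1 mol%), THF, 50 °C
Reagents that add atoms: triethylsilane, CC[SiH](CC)CC
Why: Rhodium-catalysed 1,4-hydrosilylation of an enone gives the silyl enol ether regiospecifically, so the C4'=C5' double bond keeps the sense of chirality recorded by the enone alkene and C1' is untouched.

Step 5
Reactants: 7 triethyl{[(4S)-4-{[(4-methoxybenzyl)oxy]methyl}cyclohex-1-en-1-yl]oxy}silane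
Product: 8 (2R,4S)-2-bromo-4-{[(4-methoxybenzyl)oxy]methyl}cyclohexan-1-one (bromine trans to the side chain)
Conditions: NBS, THF, −78 °C; crude product used at once
Reagents that add atoms: N-bromosuccinimide, O=C1CCC(=O)N1Br
Why: Electrophilic α-bromination of a silyl enol ether should proceed by axial attack on the half-chair that has the C1' substituent pseudo-equatorial (chair-like transition state), placing bromine at C5' trans to that substituent.

Step 6
Reactants: 8 (2R,4S)-2-bromo-4-{[(4-methoxybenzyl)oxy]methyl}cyclohexan-1-one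
Product: 9 (1S,2R,4S)-2-bromo-4-{[(4-methoxybenzyl)oxy]methyl}-1-methylcyclohexan-1-ol
Conditions: MeMgBr, CeCl3, THF, −78 °C
Reagents that add atoms: methylmagnesium bromide, C[Mg]Br
Why: Organocerium 1,2-addition to an α-bromo ketone avoids enolisation and halogen–metal exchange, and the methyl group should add anti to the axial C–Br bond (polar α-halo ketone model, axial attack), setting C4' with hydroxyl cis and methyl trans to bromine.

Step 7
Reactants: 9 (1S,2R,4S)-2-bromo-4-{[(4-methoxybenzyl)oxy]methyl}-1-methylcyclohexan-1-ol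
Product: 10 {[(1S,2R,4S)-2-bromo-4-{[(4-methoxybenzyl)oxy]methyl}-1-methylcyclohexyl]oxy}triethylsilane
Conditions: Et3SiOTf, 2,6-lutidine, CH2Cl2, −78 → 0 °C
Reagents that add atoms: triethylsilyl trifluoromethanesulfonate, CC[Si](CC)(CC)OS(=O)(=O)C(F)(F)F
Why: Silylation of a tertiary alcohol with a silyl triflate and a hindered pyridine base is reliable and masks the hydroxyl next to the bromide against the organometallic and basic steps that follow.

Step 8
Reactants: 10 {[(1S,2R,4S)-2-bromo-4-{[(4-methoxybenzyl)oxy]methyl}-1-methylcyclohexyl]oxy}triethylsilane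
Product: 11 [(1S,3R,4S)-3-bromo-4-methyl-4-(triethylsilyloxy)cyclohexyl]methanol
Conditions: DDQ, CH2Cl2–pH 7 buffer, 0 °C → rt
Reagents that add atoms: none
Why: Oxidative cleavage of a 4-methoxybenzyl ether with DDQ in buffered wet CH2Cl2 leaves the tertiary silyl ether and the secondary bromide untouched.

Step 9
Reactants: 11 [(1S,3R,4S)-3-bromo-4-methyl-4-(triethylsilyloxy)cyclohexyl]methanol
Product: 12 (1S,3R,4S)-3-bromo-4-methyl-4-(triethylsilyloxy)cyclohexane-1-carbaldehyde
Conditions: Dess–Martin periodinane, pyridine, CH2Cl2, 0 °C → rt; used directly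
Reagents that add atoms: none
Why: Dess–Martin oxidation under pyridine buffer gives the aldehyde without over-oxidation, and any epimerisation at C1' is harmless because that centre is equilibrated in step 17.

Step 10
Reactants: 13 (S)-(+)-carvone
Product: 14 (5S,6S)-6-(hydroxymethyl)-2-methyl-5-(prop-1-en-2-yl)cyclohex-2-en-1-one
Conditions: LiN(iPr)2, THF, −78 °C; CH2O (gas, from paraformaldehyde), −78 → −40 °C; H2O
Reagents that add atoms: formaldehyde, C=O
Why: Kinetic deprotonation of carvone at C6 and aldol addition to monomeric formaldehyde is an established α'-hydroxymethylation, and the electrophile should enter anti to the neighbouring isopropenyl group to give the trans-5,6 product.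

Step 11
Reactants: 14 (5S,6S)-6-(hydroxymethyl)-2-methyl-5-(prop-1-en-2-yl)cyclohex-2-en-1-one
Product: 15 N'-[(5S,6R)-6-(hydroxymethyl)-2-methyl-5-(prop-1-en-2-yl)cyclohex-2-en-1-ylidene]-4-methylbenzenesulfonohydrazide (same spatial arrangement as 14)
Conditions: TsNHNH2, EtOH, AcOH (cat.), rt
Reagents that add atoms: 4-methylbenzenesulfonohydrazide, Cc1ccc(S(=O)(=O)NN)cc1
Why: Condensation of the enone with tosylhydrazide gives the α,β-unsaturated tosylhydrazone needed for reductive transposition without change at the stereocentres, the trans-5,6 arrangement also being the more stable one.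

Step 12
Reactants: 15 N'-[(5S,6R)-6-(hydroxymethyl)-2-methyl-5-(prop-1-en-2-yl)cyclohex-2-en-1-ylidene]-4-methylbenzenesulfonohydrazide
Product: 17 [(1S,6S)-3-methyl-6-(prop-1-en-2-yl)cyclohex-2-en-1-yl]methanol, via allylic sulfonylhydrazine 16 (not isolated)
Conditions: catecholborane (excess), CHCl3, 0 °C; then NaOAc·3H2O, 60 °C
Reagents that add atoms: none
Why: Reduction of an α,β-unsaturated tosylhydrazone with catecholborane and loss of sulfinate gives an allylic diazene that expels N2 by a retro-ene hydrogen shift (reductive alkene transposition), moving the double bond to C1=C2 of the carvone ring and leaving C5 and C6 untouched.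

Step 13
Reactants: 17 [(1S,6S)-3-methyl-6-(prop-1-en-2-yl)cyclohex-2-en-1-yl]methanol
Product: 18 (3S,4S)-3-(bromomethyl)-1-methyl-4-(prop-1-en-2-yl)cyclohex-1-ene
Conditions: CBr4, PPh3, CH2Cl2, 0 °C
Reagents that add atoms: carbon tetrabromide, BrC(Br)(Br)Br
Why: Appel bromination converts the primary alcohol into the bromide under neutral conditions without affecting the two alkenes or the adjacent stereocentre.

Step 14
Reactants: 18 (3S,4S)-3-(bromomethyl)-1-methyl-4-(prop-1-en-2-yl)cyclohex-1-ene; 12 (1S,3R,4S)-3-bromo-4-methyl-4-(triethylsilyloxy)cyclohexane-1-carbaldehyde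
Product: 20 1-[(1S,3R,4S)-3-bromo-4-methyl-4-(triethylsilyloxy)cyclohexyl]-2-[(1S,6S)-3-methyl-6-(prop-1-en-2-yl)cyclohex-2-en-1-yl]ethan-1-ol (both carbinol epimers), via Grignard reagent 19 (not isolated)
Conditions: 18, Mg, THF, rt → 40 °C; then 12, THF, −78 → −40 °C; H2O
Reagents that add atoms: none
Why: Grignard formation from a primary bromide and 1,2-addition to an aldehyde at low temperature is standard, the secondary bromide and the silyl ether should not react at −78 °C, and the uncontrolled carbinol centre is removed by oxidation in step 16.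

Step 15
Reactants: 20 1-[(1S,3R,4S)-3-bromo-4-methyl-4-(triethylsilyloxy)cyclohexyl]-2-[(1S,6S)-3-methyl-6-(prop-1-en-2-yl)cyclohex-2-en-1-yl]ethan-1-ol
Product: 21 1-[(1S,3R,4S)-3-bromo-4-methyl-4-(triethylsilyloxy)cyclohexyl]-2-[(1R,2R,3S,6S)-6-methyl-3-(prop-1-en-2-yl)-7-oxabicyclo[4.1.0]heptan-2-yl]ethan-1-ol
Conditions: VO(acac)2 (cat.), tBuOOH, CH2Cl2, 0 °C → rt
Reagents that add atoms: tert-butyl hydroperoxide, CC(C)(C)OO
Why: Vanadium-catalysed hydroxyl-directed epoxidation of a bishomoallylic alcohol should deliver oxygen intramolecularly to the electron-rich trisubstituted ring-A alkene on the face that carries the carbinol side chain, setting both epoxide carbons cis to the linker and sparing the isopropenyl group.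

Step 16
Reactants: 21 1-[(1S,3R,4S)-3-bromo-4-methyl-4-(triethylsilyloxy)cyclohexyl]-2-[(1R,2R,3S,6S)-6-methyl-3-(prop-1-en-2-yl)-7-oxabicyclo[4.1.0]heptan-2-yl]ethan-1-ol
Product: 22 1-[(1S,3R,4S)-3-bromo-4-methyl-4-(triethylsilyloxy)cyclohexyl]-2-[(1R,2R,3S,6S)-6-methyl-3-(prop-1-en-2-yl)-7-oxabicyclo[4.1.0]heptan-2-yl]ethan-1-one
Conditions: Dess–Martin periodinane, pyridine, CH2Cl2, 0 °C
Reagents that add atoms: none
Why: Dess–Martin oxidation of the secondary alcohol under pyridine buffer should give the ketone without opening the epoxide and removes the uncontrolled carbinol centre.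

Step 17
Reactants: 22 1-[(1S,3R,4S)-3-bromo-4-methyl-4-(triethylsilyloxy)cyclohexyl]-2-[(1R,2R,3S,6S)-6-methyl-3-(prop-1-en-2-yl)-7-oxabicyclo[4.1.0]heptan-2-yl]ethan-1-one
Product: 23 1-[(1R,3R,4S)-3-bromo-4-methyl-4-(triethylsilyloxy)cyclohexyl]-2-[(1R,2R,3S,6S)-6-methyl-3-(prop-1-en-2-yl)-7-oxabicyclo[4.1.0]heptan-2-yl]ethan-1-one
Conditions: DBU, toluene, rt → 40 °C; 23 separated, recovered 22 resubjected
Reagents that add atoms: none
Why: Base-mediated enolisation equilibrates C1' next to the ketone toward the epimer that can hold acyl group, bromine and methyl group all equatorial with only the silyloxy group axial, whereas 22 must place either the acyl group or both bromine and methyl axial, and the cis-epoxide cannot be opened by the enolate because backside attack is geometrically impossible.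

Step 18
Reactants: 23 1-[(1R,3R,4S)-3-bromo-4-methyl-4-(triethylsilyloxy)cyclohexyl]-2-[(1R,2R,3S,6S)-6-methyl-3-(prop-1-en-2-yl)-7-oxabicyclo[4.1.0]heptan-2-yl]ethan-1-one
Product: 24 2-[(1R,3R,4S)-3-bromo-4-methyl-4-(triethylsilyloxy)cyclohexyl]-1-[(1R,2R,3S,6S)-6-methyl-3-(prop-1-en-2-yl)-7-oxabicyclo[4.1.0]heptan-2-yl]-3-(trimethylsilyl)propan-2-ol (both carbinol epimers)
Conditions: Me3SiCH2MgCl, CeCl3, THF, −78 → 0 °C
Reagents that add atoms: (trimethylsilyl)methylmagnesium chloride, C[Si](C)(C)C[Mg]Cl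
Why: Cerium-mediated addition of the silylmethyl nucleophile (first stage of a Peterson olefination) adds to hindered, enolisable ketones without deprotonation, so the C1' configuration reached in step 17 is kept and the new carbinol centre is lost in step 19.

Step 19
Reactants: 24 2-[(1R,3R,4S)-3-bromo-4-methyl-4-(triethylsilyloxy)cyclohexyl]-1-[(1R,2R,3S,6S)-6-methyl-3-(prop-1-en-2-yl)-7-oxabicyclo[4.1.0]heptan-2-yl]-3-(trimethylsilyl)propan-2-ol
Product: 25 {[(1S,2R,4R)-2-bromo-1-methyl-4-{3-[(1R,2R,3S,6S)-6-methyl-3-(prop-1-en-2-yl)-7-oxabicyclo[4.1.0]heptan-2-yl]prop-1-en-2-yl}cyclohexyl]oxy}triethylsilane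
Conditions: KH, THF, 0 °C → rt
Reagents that add atoms: none
Why: Base-induced syn-elimination of the β-hydroxysilane (Peterson olefination) gives the 1,1-disubstituted alkene at a stage where no carbonyl remains to epimerise C1'.

Step 20
Reactants: 25 {[(1S,2R,4R)-2-bromo-1-methyl-4-{3-[(1R,2R,3S,6S)-6-methyl-3-(prop-1-en-2-yl)-7-oxabicyclo[4.1.0]heptan-2-yl]prop-1-en-2-yl}cyclohexyl]oxy}triethylsilane
Product: 26 (1S,2R,4R)-2-bromo-1-methyl-4-{3-[(1R,2R,3S,6S)-6-methyl-3-(prop-1-en-2-yl)-7-oxabicyclo[4.1.0]heptan-2-yl]prop-1-en-2-yl}cyclohexan-1-ol (CNP0213097.1)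
Conditions: Bu4NF, AcOH, THF, rt
Reagents that add atoms: none
Why: Fluoride cleaves the tertiary triethylsilyl ether, and acetic acid buffering should keep the liberated alkoxide from attacking the neighbouring bromide or the epoxide.

**Compound list**

1 | propane-1,3-diol | OCCCO | starting material
2 | 3-[(4-methoxybenzyl)oxy]propan-1-ol | COc1ccc(COCCCO)cc1 | intermediate
3 | 3-[(4-methoxybenzyl)oxy]propanal | COc1ccc(COCCC=O)cc1 | intermediate
4 | methyl vinyl ketone (but-3-en-2-one) | CC(=O)C=C | starting material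
5 | (R)-2-{[(4-methoxybenzyl)oxy]methyl}-5-oxohexanal | O=C[C@@H](COCc1ccc(OC)cc1)CCC(C)=O | intermediate (not isolated)
6 | (S)-4-{[(4-methoxybenzyl)oxy]methyl}cyclohex-2-en-1-one | COc1ccc(COC[C@H]2CCC(=O)C=C2)cc1 | intermediate
7 | triethyl{[(4S)-4-{[(4-methoxybenzyl)oxy]methyl}cyclohex-1-en-1-yl]oxy}silane | CC[Si](CC)(CC)OC1=CC[C@@H](COCc2ccc(OC)cc2)CC1 | intermediate
8 | (2R,4S)-2-bromo-4-{[(4-methoxybenzyl)oxy]methyl}cyclohexan-1-one (trans) | O=C1CC[C@H](COCc2ccc(OC)cc2)C[C@H]1Br | intermediate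
9 | (1S,2R,4S)-2-bromo-4-{[(4-methoxybenzyl)oxy]methyl}-1-methylcyclohexan-1-ol | C[C@]1(O)CC[C@H](COCc2ccc(OC)cc2)C[C@H]1Br | intermediate
10 | {[(1S,2R,4S)-2-bromo-4-{[(4-methoxybenzyl)oxy]methyl}-1-methylcyclohexyl]oxy}triethylsilane | C[C@]1(O[Si](CC)(CC)CC)CC[C@H](COCc2ccc(OC)cc2)C[C@H]1Br | intermediate
11 | [(1S,3R,4S)-3-bromo-4-methyl-4-(triethylsilyloxy)cyclohexyl]methanol | C[C@]1(O[Si](CC)(CC)CC)CC[C@H](CO)C[C@H]1Br | intermediate
12 | (1S,3R,4S)-3-bromo-4-methyl-4-(triethylsilyloxy)cyclohexane-1-carbaldehyde | C[C@]1(O[Si](CC)(CC)CC)CC[C@H](C=O)C[C@H]1Br | intermediate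
13 | (S)-(+)-carvone | CC1=CC[C@@H](CC1=O)C(C)=C | starting material
14 | (5S,6S)-6-(hydroxymethyl)-2-methyl-5-(prop-1-en-2-yl)cyclohex-2-en-1-one (trans) | CC1=CC[C@@H]([C@@H](CO)C1=O)C(C)=C | intermediate
15 | N'-[(5S,6R)-6-(hydroxymethyl)-2-methyl-5-(prop-1-en-2-yl)cyclohex-2-en-1-ylidene]-4-methylbenzenesulfonohydrazide (C=N geometry not defined) | CC1=CC[C@@H]([C@@H](CO)C1=NNS(=O)(=O)c2ccc(C)cc2)C(C)=C | intermediate
16 | N'-[6-(hydroxymethyl)-2-methyl-5-(prop-1-en-2-yl)cyclohex-2-en-1-yl]-4-methylbenzenesulfonohydrazide (C5 and C6 as in 15, C1 undefined) | CC1=CC[C@@H]([C@@H](CO)C1NNS(=O)(=O)c2ccc(C)cc2)C(C)=C | intermediate (not isolated)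
17 | [(1S,6S)-3-methyl-6-(prop-1-en-2-yl)cyclohex-2-en-1-yl]methanol | CC1=C[C@H](CO)[C@H](CC1)C(C)=C | intermediate
18 | (3S,4S)-3-(bromomethyl)-1-methyl-4-(prop-1-en-2-yl)cyclohex-1-ene | CC1=C[C@H](CBr)[C@H](CC1)C(C)=C | intermediate
19 | {[(1S,6S)-3-methyl-6-(prop-1-en-2-yl)cyclohex-2-en-1-yl]methyl}magnesium bromide | CC1=C[C@H](C[Mg]Br)[C@H](CC1)C(C)=C | intermediate (not isolated)
20 | 1-[(1S,3R,4S)-3-bromo-4-methyl-4-(triethylsilyloxy)cyclohexyl]-2-[(1S,6S)-3-methyl-6-(prop-1-en-2-yl)cyclohex-2-en-1-yl]ethan-1-ol (both carbinol epimers) | C[C@]1(O[Si](CC)(CC)CC)CC[C@H](C(O)C[C@H]2C=C(C)CC[C@@H]2C(C)=C)C[C@H]1Br | intermediate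
21 | 1-[(1S,3R,4S)-3-bromo-4-methyl-4-(triethylsilyloxy)cyclohexyl]-2-[(1R,2R,3S,6S)-6-methyl-3-(prop-1-en-2-yl)-7-oxabicyclo[4.1.0]heptan-2-yl]ethan-1-ol (both carbinol epimers) | C[C@]1(O[Si](CC)(CC)CC)CC[C@H](C(O)C[C@H]2[C@H]3O[C@@]3(C)CC[C@@H]2C(C)=C)C[C@H]1Br | intermediate
22 | 1-[(1S,3R,4S)-3-bromo-4-methyl-4-(triethylsilyloxy)cyclohexyl]-2-[(1R,2R,3S,6S)-6-methyl-3-(prop-1-en-2-yl)-7-oxabicyclo[4.1.0]heptan-2-yl]ethan-1-one | C[C@]1(O[Si](CC)(CC)CC)CC[C@H](C(=O)C[C@H]2[C@H]3O[C@@]3(C)CC[C@@H]2C(C)=C)C[C@H]1Br | intermediate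
23 | 1-[(1R,3R,4S)-3-bromo-4-methyl-4-(triethylsilyloxy)cyclohexyl]-2-[(1R,2R,3S,6S)-6-methyl-3-(prop-1-en-2-yl)-7-oxabicyclo[4.1.0]heptan-2-yl]ethan-1-one | C[C@]1(O[Si](CC)(CC)CC)CC[C@@H](C(=O)C[C@H]2[C@H]3O[C@@]3(C)CC[C@@H]2C(C)=C)C[C@H]1Br | intermediate
24 | 2-[(1R,3R,4S)-3-bromo-4-methyl-4-(triethylsilyloxy)cyclohexyl]-1-[(1R,2R,3S,6S)-6-methyl-3-(prop-1-en-2-yl)-7-oxabicyclo[4.1.0]heptan-2-yl]-3-(trimethylsilyl)propan-2-ol (both carbinol epimers) | C[C@]1(O[Si](CC)(CC)CC)CC[C@@H](C(O)(C[Si](C)(C)C)C[C@H]2[C@H]3O[C@@]3(C)CC[C@@H]2C(C)=C)C[C@H]1Br | intermediate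
25 | {[(1S,2R,4R)-2-bromo-1-methyl-4-{3-[(1R,2R,3S,6S)-6-methyl-3-(prop-1-en-2-yl)-7-oxabicyclo[4.1.0]heptan-2-yl]prop-1-en-2-yl}cyclohexyl]oxy}triethylsilane | C[C@]1(O[Si](CC)(CC)CC)CC[C@@H](C(=C)C[C@H]2[C@H]3O[C@@]3(C)CC[C@@H]2C(C)=C)C[C@H]1Br | intermediate
26 | (1S,2R,4R)-2-bromo-1-methyl-4-{3-[(1R,2R,3S,6S)-6-methyl-3-(prop-1-en-2-yl)-7-oxabicyclo[4.1.0]heptan-2-yl]prop-1-en-2-yl}cyclohexan-1-ol | C=C(C[C@@H]1[C@@H](C(=C)C)CC[C@]2(C)O[C@H]12)[C@@H]1CC[C@](C)(O)[C@H](Br)C1 | target

**Step count and risks**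

Total: 20 steps. Longest linear sequence: 16 steps (steps 1–9 and 14–20, from propane-1,3-diol); the ring-A branch from (S)-carvone is 4 steps (10–13).

Step 17 (inversion of C1' by equilibration). The equilibrium may not lie far enough on the side of 23, because the unwanted epimer can relieve strain by ring inversion, and prolonged base may eliminate HBr. The fallback sets C1' directly with the other catalyst enantiomer and places bromine by equilibration instead. It sets out from 3 and 4. Step 3 with the (S)-configured catalyst gives (R)-4-{[(4-methoxybenzyl)oxy]methyl}cyclohex-2-en-1-one F1. Hydrosilylation as in step 4 gives the (4R)-triethylsilyl enol ether F2. NBS gives the trans bromo ketone F3, which HBr (cat.) in AcOH equilibrates through the enol; the cis (equatorial) bromo ketone F4 is separated and the remainder re-equilibrated. MeTi(OiPr)3, which transfers methyl from the equatorial side, gives the bromohydrin F5 with C1', C4' and C5' as in the target. The conditions of steps 7–9 give the silyl ether F6, the primary alcohol F7 and the aldehyde F8. Addition of 19 as in step 14 gives the secondary alcohol F9, directed epoxidation as in step 15 gives the epoxy alcohol F10, and oxidation as in step 16 returns to the route at 23.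

Step 15 (directed epoxidation). Oxygen transfer through the long tether may be slow or poorly face-selective, and the isopropenyl group or the carbinol may be oxidised instead. The fallback directs the epoxidation from the closer, homoallylic primary hydroxyl before the fragments are joined. It sets out from 17. VO(acac)2 and tBuOOH give the cis-epoxy alcohol [(1R,2S,3S,6S)-6-methyl-3-(prop-1-en-2-yl)-7-oxabicyclo[4.1.0]heptan-2-yl]methanol F11. I2, PPh3 and imidazole give the epoxy iodide F12. Iodine–lithium exchange with tBuLi in Et2O–pentane at −78 °C gives the alkyllithium F13, not isolated; its carbanion cannot reach the back side of the cis-epoxide. Addition to 12 at −78 °C returns to the route at 21.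

Step 3 (key step). The ether oxygen may be lost by β-elimination from the enamine or the aldehyde enolate, and the stereocentre may partly racemise during base-mediated ring closure. The fallback replaces the catalytic Michael addition by an auxiliary-controlled alkylation (Enders hydrazone alkylation). It sets out from 3. Condensation with (S)-1-amino-2-(methoxymethyl)pyrrolidine gives the hydrazone F14. LiN(iPr)2 in THF at −100 °C followed by 2-(2-iodoethyl)-2-methyl-1,3-dioxolane gives the alkylated hydrazone F15, with the new centre arranged as in 5. Two-phase aqueous oxalic acid and then dilute HCl release the aldehyde and the ketone and return to the route at 5, which is cyclised to 6 with LiOH as in step 3.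

**Further compounds**

F1 | step 17 | (R)-4-{[(4-methoxybenzyl)oxy]methyl}cyclohex-2-en-1-one | COc1ccc(COC[C@@H]2CCC(=O)C=C2)cc1
F2 | step 17 | triethyl{[(4R)-4-{[(4-methoxybenzyl)oxy]methyl}cyclohex-1-en-1-yl]oxy}silane | CC[Si](CC)(CC)OC1=CC[C@H](COCc2ccc(OC)cc2)CC1
F3 | step 17 | (2S,4R)-2-bromo-4-{[(4-methoxybenzyl)oxy]methyl}cyclohexan-1-one (trans) | O=C1CC[C@@H](COCc2ccc(OC)cc2)C[C@@H]1Br
F4 | step 17 | (2R,4R)-2-bromo-4-{[(4-methoxybenzyl)oxy]methyl}cyclohexan-1-one (cis) | O=C1CC[C@@H](COCc2ccc(OC)cc2)C[C@H]1Br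
F5 | step 17 | (1S,2R,4R)-2-bromo-4-{[(4-methoxybenzyl)oxy]methyl}-1-methylcyclohexan-1-ol | C[C@]1(O)CC[C@@H](COCc2ccc(OC)cc2)C[C@H]1Br
F6 | step 17 | {[(1S,2R,4R)-2-bromo-4-{[(4-methoxybenzyl)oxy]methyl}-1-methylcyclohexyl]oxy}triethylsilane | C[C@]1(O[Si](CC)(CC)CC)CC[C@@H](COCc2ccc(OC)cc2)C[C@H]1Br
F7 | step 17 | [(1R,3R,4S)-3-bromo-4-methyl-4-(triethylsilyloxy)cyclohexyl]methanol | C[C@]1(O[Si](CC)(CC)CC)CC[C@@H](CO)C[C@H]1Br
F8 | step 17 | (1R,3R,4S)-3-bromo-4-methyl-4-(triethylsilyloxy)cyclohexane-1-carbaldehyde | C[C@]1(O[Si](CC)(CC)CC)CC[C@@H](C=O)C[C@H]1Br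
F9 | step 17 | 1-[(1R,3R,4S)-3-bromo-4-methyl-4-(triethylsilyloxy)cyclohexyl]-2-[(1S,6S)-3-methyl-6-(prop-1-en-2-yl)cyclohex-2-en-1-yl]ethan-1-ol (both carbinol epimers) | C[C@]1(O[Si](CC)(CC)CC)CC[C@@H](C(O)C[C@H]2C=C(C)CC[C@@H]2C(C)=C)C[C@H]1Br
F10 | step 17 | 1-[(1R,3R,4S)-3-bromo-4-methyl-4-(triethylsilyloxy)cyclohexyl]-2-[(1R,2R,3S,6S)-6-methyl-3-(prop-1-en-2-yl)-7-oxabicyclo[4.1.0]heptan-2-yl]ethan-1-ol (both carbinol epimers) | C[C@]1(O[Si](CC)(CC)CC)CC[C@@H](C(O)C[C@H]2[C@H]3O[C@@]3(C)CC[C@@H]2C(C)=C)C[C@H]1Br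
F11 | step 15 | [(1R,2S,3S,6S)-6-methyl-3-(prop-1-en-2-yl)-7-oxabicyclo[4.1.0]heptan-2-yl]methanol | OC[C@H]1[C@H]2O[C@@]2(C)CC[C@@H]1C(C)=C
F12 | step 15 | (1S,4S,5R,6R)-5-(iodomethyl)-1-methyl-4-(prop-1-en-2-yl)-7-oxabicyclo[4.1.0]heptane | IC[C@H]1[C@H]2O[C@@]2(C)CC[C@@H]1C(C)=C
F13 | step 15 | {[(1R,2R,3S,6S)-6-methyl-3-(prop-1-en-2-yl)-7-oxabicyclo[4.1.0]heptan-2-yl]methyl}lithium | [Li]C[C@H]1[C@H]2O[C@@]2(C)CC[C@@H]1C(C)=C
F14 | step 3 | (E)-N-[(2S)-2-(methoxymethyl)pyrrolidin-1-yl]-3-[(4-methoxybenzyl)oxy]propan-1-imine | COC[C@@H]1CCCN1/N=C/CCOCc2ccc(OC)cc2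
F15 | step 3 | (E,2S)-N-[(2S)-2-(methoxymethyl)pyrrolidin-1-yl]-2-{[(4-methoxybenzyl)oxy]methyl}-4-(2-methyl-1,3-dioxolan-2-yl)butan-1-imine | COC[C@@H]1CCCN1/N=C/[C@@H](COCc2ccc(OC)cc2)CCC3(C)OCCO3
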